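**Plan**

1. Retrosynthesis: the three MOM ethers come off last. The C3 configuration is traced back to the racemic ketone through a cis-chroman-4-ol made by dynamic kinetic resolution. Ring C is then cut at O1–C8a and C4–C4a together, leaving a 3,5-dioxygenated 4-prenylbenzyne and a 2-aryl-3-silyloxypropanoate.
2. Enabling feature: the oxygen on C5 of ring A, next to C4a, polarises the C4a≡C8a aryne so that the alkoxide enters at C8a and the carbanion at C4a acylates. The C6 prenyl group lies between two equal oxygens of a symmetric arene, so the choice between C6 and C8 never arises.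
3. Forward, ring A piece (steps 1–6): 1,3-bis(methoxymethoxy)benzene is prenylated by lithiation, borylated and oxidised at C5, then silylated ortho to a carbamate and converted to the silyl triflate.
4. Forward, ring B piece (steps 7–10): methyl (3-bromo-4-hydroxyphenyl)acetate is MOM-protected, prenylated by Negishi coupling, hydroxymethylated and silylated. Step 11 joins the two pieces and closes ring C, racemic at C3.
5. Stereochemistry: catalyst control in a Noyori–Ikariya transfer hydrogenation with dynamic kinetic resolution (step 12). The C4 carbinol is then erased (step 13) and the MOM groups are removed with acid, avoiding base at the enolisable C3.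

Key step: step 11

Remark: compounds 1 and 13 are taken as purchasable; the (R,R) catalyst in step 12 is assigned by analogy with the usual facial preference of this catalyst class on benzo-fused cyclic aryl ketones, and the (S,S) catalyst would be used if the sense proved opposite.

**Route**

Step 1
Reactants: 1 1,3-bis(methoxymethoxy)benzene
Product: 3 1,3-bis(methoxymethoxy)-2-(3-methylbut-2-en-1-yl)benzene, via aryllithium 2 (not isolated)
Conditions: n-BuLi, TMEDA, THF, 0 °C; then prenyl bromide, −78 °C to rt
Reagents that add atoms: prenyl bromide (1-bromo-3-methylbut-2-ene), CC(C)=CCBr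
Why: Directed ortho-metalation occurs at C2, the ring position flanked by both MOM ethers, and the aryllithium is alkylated by SN2 displacement at the primary carbon of prenyl bromide.

Step 2
Reactants: 3 1,3-bis(methoxymethoxy)-2-(3-methylbut-2-en-1-yl)benzene
Product: 4 2-[3,5-bis(methoxymethoxy)-4-(3-methylbut-2-en-1-yl)phenyl]-4,4,5,5-tetramethyl-1,3,2-dioxaborolane
Conditions: B2pin2, [Ir(OMe)(cod)]2 (1.5 mol %), 4,4'-di-tert-butyl-2,2'-bipyridine (3 mol %), THF, 60 °C
Reagents that add atoms: bis(pinacolato)diboron, CC1(C)OB(OC1(C)C)B1OC(C)(C)C(C)(C)O1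
Why: Iridium-catalysed aromatic C–H borylation is governed by sterics and C5 is the only ring C–H without an ortho substituent, while the trisubstituted prenyl alkene and the acetals are not expected to interfere.

Step 3
Reactants: 4 2-[3,5-bis(methoxymethoxy)-4-(3-methylbut-2-en-1-yl)phenyl]-4,4,5,5-tetramethyl-1,3,2-dioxaborolane
Product: 5 3,5-bis(methoxymethoxy)-4-(3-methylbut-2-en-1-yl)phenol
Conditions: H2O2 (30% aq.), NaOH, THF, 0 °C
Reagents that add atoms: hydrogen peroxide, OO
Why: Oxidation of the arylboronate by alkaline hydroperoxide (1,2-aryl shift from boron to oxygen) gives the phenol, and alkaline peroxide does not epoxidise an unactivated alkene.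

Step 4
Reactants: 5 3,5-bis(methoxymethoxy)-4-(3-methylbut-2-en-1-yl)phenol
Product: 6 3,5-bis(methoxymethoxy)-4-(3-methylbut-2-en-1-yl)phenyl N-(propan-2-yl)carbamate
Conditions: i-PrNCO, Et3N (cat.), CH2Cl2, rt
Reagents that add atoms: isopropyl isocyanate, CC(C)N=C=O
Why: Amine-catalysed addition of the phenol to the isocyanate (carbamoylation) installs a strong ortho-directing group that can later be removed under mild base.

Step 5
Reactants: 6 3,5-bis(methoxymethoxy)-4-(3-methylbut-2-en-1-yl)phenyl N-(propan-2-yl)carbamate
Product: 10 3,5-bis(methoxymethoxy)-4-(3-methylbut-2-en-1-yl)-2-(trimethylsilyl)phenyl N-(propan-2-yl)carbamate, via N-silyl carbamate 7 (not isolated), via aryllithium 8 (not isolated), via N-silyl arylsilane 9 (not isolated)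
Conditions: TBSOTf, TMEDA, Et2O, 0 °C to rt; n-BuLi, TMEDA, −78 °C; TMSCl, −78 °C to rt; brief cold aq. NaHSO4 work-up
Reagents that add atoms: chlorotrimethylsilane, C[Si](C)(C)Cl
Why: After N-silylation in the flask, carbamate-directed ortho-metalation takes place at the ring carbon between the carbamate oxygen and a MOM ether (two such positions, equal by symmetry) and the aryllithium is silylated at carbon, the N–Si bond being hydrolysed on work-up.

Step 6
Reactants: 10 3,5-bis(methoxymethoxy)-4-(3-methylbut-2-en-1-yl)-2-(trimethylsilyl)phenyl N-(propan-2-yl)carbamate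
Product: 12 3,5-bis(methoxymethoxy)-4-(3-methylbut-2-en-1-yl)-2-(trimethylsilyl)phenyl trifluoromethanesulfonate, via silylphenol 11 (not isolated)
Conditions: DBU, Et2NH, MeCN, 40 °C; then PhNTf2, rt
Reagents that add atoms: N-phenylbis(trifluoromethanesulfonimide), O=S(=O)(N(c1ccccc1)S(=O)(=O)C(F)(F)F)C(F)(F)F
Why: Base-induced elimination of the secondary carbamate (E1cB, the isocyanate being trapped by diethylamine) frees the hindered phenoxide, which is sulfonylated in the same flask by the mild triflyl donor to give the ortho-silylaryl triflate.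

Step 7
Reactants: 13 methyl (3-bromo-4-hydroxyphenyl)acetate
Product: 14 methyl [3-bromo-4-(methoxymethoxy)phenyl]acetate
Conditions: MOMCl, i-Pr2NEt, CH2Cl2, 0 °C to rt
Reagents that add atoms: chloromethyl methyl ether, COCCl
Why: Williamson-type O-alkylation of the phenol with the reactive α-chloro ether under amine base leaves the ester untouched.

Step 8
Reactants: 14 methyl [3-bromo-4-(methoxymethoxy)phenyl]acetate
Product: 15 methyl [4-(methoxymethoxy)-3-(3-methylbut-2-en-1-yl)phenyl]acetate
Conditions: prenylzinc bromide (from prenyl bromide, Zn dust, LiCl, THF), Pd(OAc)2 (2 mol %), CPhos (4 mol %), THF, rt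
Reagents that add atoms: prenylzinc bromide, CC(C)=CC[Zn]Br (made in the flask from prenyl bromide, CC(C)=CCBr, and zinc)
Why: Negishi coupling of the aryl bromide with the prenylzinc reagent should give the linear prenyl arene because the bulky biarylphosphine favours reductive elimination at the unsubstituted allyl terminus, and the organozinc tolerates the ester.

Step 9
Reactants: 15 methyl [4-(methoxymethoxy)-3-(3-methylbut-2-en-1-yl)phenyl]acetate
Product: 16 methyl (2RS)-3-hydroxy-2-[4-(methoxymethoxy)-3-(3-methylbut-2-en-1-yl)phenyl]propanoate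
Conditions: paraformaldehyde (1.1 equiv), NaOMe (5 mol %), DMSO, rt
Reagents that add atoms: formaldehyde (as paraformaldehyde), C=O
Why: Aldol addition of the ester enolate to formaldehyde (hydroxymethylation) under catalytic base gives the racemic 3-hydroxy ester, the mild conditions limiting dehydration and double addition.

Step 10
Reactants: 16 methyl (2RS)-3-hydroxy-2-[4-(methoxymethoxy)-3-(3-methylbut-2-en-1-yl)phenyl]propanoate
Product: 17 methyl (2RS)-2-[4-(methoxymethoxy)-3-(3-methylbut-2-en-1-yl)phenyl]-3-[(trimethylsilyl)oxy]propanoate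
Conditions: TMSCl, Et3N, CH2Cl2, 0 °C; filtration under argon, no aqueous work-up
Reagents that add atoms: chlorotrimethylsilane, C[Si](C)(C)Cl
Why: Silylation of the primary alcohol gives the silyl ether from which fluoride can release a free alkoxide in step 11 without leaving an O–H proton in the flask.

Step 11
Reactants: 12 3,5-bis(methoxymethoxy)-4-(3-methylbut-2-en-1-yl)-2-(trimethylsilyl)phenyl trifluoromethanesulfonate; 17 methyl (2RS)-2-[4-(methoxymethoxy)-3-(3-methylbut-2-en-1-yl)phenyl]-3-[(trimethylsilyl)oxy]propanoate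
Product: 21 (3RS)-5,7-bis(methoxymethoxy)-3-[4-(methoxymethoxy)-3-(3-methylbut-2-en-1-yl)phenyl]-6-(3-methylbut-2-en-1-yl)-2,3-dihydro-4H-chromen-4-one, via cesium alkoxide 18 (not isolated), via aryne 19 (not isolated), via aryl anion 20 (not isolated)
Conditions: CsF (4 equiv), dry THF, 65 °C; 12 (1.3 equiv) and 17 premixed
Reagents that add atoms: none
Why: Proposed new method: fluoride removes both trimethylsilyl groups, so the cesium alkoxide 18 and the aryne 19 (C4a≡C8a of ring A) form side by side with no O–H proton present; the alkoxide adds to C8a, the carbanion 20 that results at C4a attacks the methyl ester and expels methoxide, which closes ring C by a 6-exo-trig acyl substitution and makes the O1–C8a and C4–C4a bonds in one operation. The closest known reaction types are the annulation of arynes with salicylate esters to xanthones (oxygen addition, then intramolecular acyl capture) and the insertion of arynes into the N–C(=O) bond of β-lactams; an aliphatic 3-hydroxy ester has not been shown to do this. The step needs regioselectivity, and the MOM-protected oxygen on C5 secures it: its inductive pull distorts the aryne so that the nucleophile enters at the remote carbon C8a and the charge develops at C4a, as 3-alkoxyarynes do in general, and because the prenyl group already sits between the two oxygens this places it at C6 and not at C8. It also needs acyl capture to outrun protonation or α-deprotonation, which the silyl ether (free alkoxide instead of a hydrogen-bonded alcohol), the aprotic solvent and the six-membered transition state are meant to secure; released methoxide can desilylate further 17 or 12 and so carries the reaction on. No stereocenter is set here: C3 stays racemic on purpose, since an α-aryl ketone would not hold its configuration in this basic medium, and it is set in step 12.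

Step 12
Reactants: 21 (3RS)-5,7-bis(methoxymethoxy)-3-[4-(methoxymethoxy)-3-(3-methylbut-2-en-1-yl)phenyl]-6-(3-methylbut-2-en-1-yl)-2,3-dihydro-4H-chromen-4-one
Product: 22 (3R,4R)-5,7-bis(methoxymethoxy)-3-[4-(methoxymethoxy)-3-(3-methylbut-2-en-1-yl)phenyl]-6-(3-methylbut-2-en-1-yl)-3,4-dihydro-2H-chromen-4-ol
Conditions: RuCl[(R,R)-TsDPEN](p-cymene) (3 mol %), HCO2H/Et3N (amine-rich), EtOAc, 40 °C
Reagents that add atoms: none
Why: Noyori–Ikariya asymmetric transfer hydrogenation with dynamic kinetic resolution: triethylamine equilibrates C3 through the enol, the (R,R) catalyst reduces the (3R) ketone faster and delivers hydride to the carbonyl face anti to the 3-aryl group, which should give the cis (3R,4R) alcohol, so that C3 and C4 are both set by the catalyst.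

Step 13
Reactants: 22 (3R,4R)-5,7-bis(methoxymethoxy)-3-[4-(methoxymethoxy)-3-(3-methylbut-2-en-1-yl)phenyl]-6-(3-methylbut-2-en-1-yl)-3,4-dihydro-2H-chromen-4-ol
Product: 23 (3R)-5,7-bis(methoxymethoxy)-3-[4-(methoxymethoxy)-3-(3-methylbut-2-en-1-yl)phenyl]-6-(3-methylbut-2-en-1-yl)-2,3-dihydro-4H-chromen-4-one
Conditions: Dess–Martin periodinane, NaHCO3, CH2Cl2, 0 °C
Reagents that add atoms: none
Why: Dess–Martin oxidation under bicarbonate buffer returns the ketone without a base strong enough to enolise C3, so the (3R) configuration set in step 12 should be retained.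

Step 14
Reactants: 23 (3R)-5,7-bis(methoxymethoxy)-3-[4-(methoxymethoxy)-3-(3-methylbut-2-en-1-yl)phenyl]-6-(3-methylbut-2-en-1-yl)-2,3-dihydro-4H-chromen-4-one
Product: 24 (3R)-5,7-dihydroxy-3-[4-hydroxy-3-(3-methylbut-2-en-1-yl)phenyl]-6-(3-methylbut-2-en-1-yl)-2,3-dihydro-4H-chromen-4-one
Conditions: aq. HCl (3 M), MeOH, rt to 40 °C, stopped at full conversion
Reagents that add atoms: none
Why: Acid-catalysed acetal cleavage (transacetalisation to dimethoxymethane) removes the three phenolic MOM ethers, acid being chosen because C3 epimerises fastest through the enolate, and the mild temperature limits cyclisation of the prenyl groups onto the phenols.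

**Compound list**

1 | 1,3-bis(methoxymethoxy)benzene | COCOc1cccc(OCOC)c1 | starting material
2 | [2,6-bis(methoxymethoxy)phenyl]lithium (not isolated) | [Li]c1c(OCOC)cccc1OCOC | intermediate
3 | 1,3-bis(methoxymethoxy)-2-(3-methylbut-2-en-1-yl)benzene | COCOc1cccc(OCOC)c1CC=C(C)C | intermediate
4 | 2-[3,5-bis(methoxymethoxy)-4-(3-methylbut-2-en-1-yl)phenyl]-4,4,5,5-tetramethyl-1,3,2-dioxaborolane | COCOc1cc(B2OC(C)(C)C(C)(C)O2)cc(OCOC)c1CC=C(C)C | intermediate
5 | 3,5-bis(methoxymethoxy)-4-(3-methylbut-2-en-1-yl)phenol | COCOc1cc(O)cc(OCOC)c1CC=C(C)C | intermediate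
6 | 3,5-bis(methoxymethoxy)-4-(3-methylbut-2-en-1-yl)phenyl N-(propan-2-yl)carbamate | COCOc1cc(OC(=O)NC(C)C)cc(OCOC)c1CC=C(C)C | intermediate
7 | 3,5-bis(methoxymethoxy)-4-(3-methylbut-2-en-1-yl)phenyl N-[tert-butyl(dimethyl)silyl]-N-(propan-2-yl)carbamate (not isolated) | COCOc1cc(OC(=O)N(C(C)C)[Si](C)(C)C(C)(C)C)cc(OCOC)c1CC=C(C)C | intermediate
8 | 2-lithio derivative of 7, lithium on the ring carbon between the carbamate oxygen and a MOM ether (not isolated) | COCOc1cc(OC(=O)N(C(C)C)[Si](C)(C)C(C)(C)C)c([Li])c(OCOC)c1CC=C(C)C | intermediate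
9 | 3,5-bis(methoxymethoxy)-4-(3-methylbut-2-en-1-yl)-2-(trimethylsilyl)phenyl N-[tert-butyl(dimethyl)silyl]-N-(propan-2-yl)carbamate (not isolated) | COCOc1cc(OC(=O)N(C(C)C)[Si](C)(C)C(C)(C)C)c([Si](C)(C)C)c(OCOC)c1CC=C(C)C | intermediate
10 | 3,5-bis(methoxymethoxy)-4-(3-methylbut-2-en-1-yl)-2-(trimethylsilyl)phenyl N-(propan-2-yl)carbamate | COCOc1cc(OC(=O)NC(C)C)c([Si](C)(C)C)c(OCOC)c1CC=C(C)C | intermediate
11 | 3,5-bis(methoxymethoxy)-4-(3-methylbut-2-en-1-yl)-2-(trimethylsilyl)phenol, present as its amidinium phenoxide (not isolated) | COCOc1cc(O)c([Si](C)(C)C)c(OCOC)c1CC=C(C)C | intermediate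
12 | 3,5-bis(methoxymethoxy)-4-(3-methylbut-2-en-1-yl)-2-(trimethylsilyl)phenyl trifluoromethanesulfonate | COCOc1cc(OS(=O)(=O)C(F)(F)F)c([Si](C)(C)C)c(OCOC)c1CC=C(C)C | intermediate
13 | methyl (3-bromo-4-hydroxyphenyl)acetate | COC(=O)Cc1ccc(O)c(Br)c1 | starting material
14 | methyl [3-bromo-4-(methoxymethoxy)phenyl]acetate | COC(=O)Cc1ccc(OCOC)c(Br)c1 | intermediate
15 | methyl [4-(methoxymethoxy)-3-(3-methylbut-2-en-1-yl)phenyl]acetate | COC(=O)Cc1ccc(OCOC)c(CC=C(C)C)c1 | intermediate
16 | methyl (2RS)-3-hydroxy-2-[4-(methoxymethoxy)-3-(3-methylbut-2-en-1-yl)phenyl]propanoate (racemic) | COC(=O)C(CO)c1ccc(OCOC)c(CC=C(C)C)c1 | intermediate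
17 | methyl (2RS)-2-[4-(methoxymethoxy)-3-(3-methylbut-2-en-1-yl)phenyl]-3-[(trimethylsilyl)oxy]propanoate (racemic) | COC(=O)C(CO[Si](C)(C)C)c1ccc(OCOC)c(CC=C(C)C)c1 | intermediate
18 | cesium alkoxide of 16 (racemic, not isolated) | COC(=O)C(C[O-])c1ccc(OCOC)c(CC=C(C)C)c1.[Cs+] | intermediate
19 | 3,5-bis(methoxymethoxy)-4-(3-methylbut-2-en-1-yl)-1,2-didehydrobenzene (aryne, not isolated) | COCOC1=CC#CC(OCOC)=C1CC=C(C)C | intermediate
20 | cesium salt of the aryl anion methyl 3-[2-cesio-3,5-bis(methoxymethoxy)-4-(3-methylbut-2-en-1-yl)phenoxy]-2-[4-(methoxymethoxy)-3-(3-methylbut-2-en-1-yl)phenyl]propanoate (racemic, not isolated) | COC(=O)C(COc1cc(OCOC)c(CC=C(C)C)c(OCOC)[c-]1)c1ccc(OCOC)c(CC=C(C)C)c1.[Cs+] | intermediate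
21 | (3RS)-5,7-bis(methoxymethoxy)-3-[4-(methoxymethoxy)-3-(3-methylbut-2-en-1-yl)phenyl]-6-(3-methylbut-2-en-1-yl)-2,3-dihydro-4H-chromen-4-one (racemic) | COCOc1ccc(C2COc3cc(OCOC)c(CC=C(C)C)c(OCOC)c3C2=O)cc1CC=C(C)C | intermediate
22 | (3R,4R)-5,7-bis(methoxymethoxy)-3-[4-(methoxymethoxy)-3-(3-methylbut-2-en-1-yl)phenyl]-6-(3-methylbut-2-en-1-yl)-3,4-dihydro-2H-chromen-4-ol (cis) | COCOc1ccc([C@@H]2COc3cc(OCOC)c(CC=C(C)C)c(OCOC)c3[C@@H]2O)cc1CC=C(C)C | intermediate
23 | (3R)-5,7-bis(methoxymethoxy)-3-[4-(methoxymethoxy)-3-(3-methylbut-2-en-1-yl)phenyl]-6-(3-methylbut-2-en-1-yl)-2,3-dihydro-4H-chromen-4-one | COCOc1ccc([C@@H]2COc3cc(OCOC)c(CC=C(C)C)c(OCOC)c3C2=O)cc1CC=C(C)C | intermediate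
24 | (3R)-5,7-dihydroxy-3-[4-hydroxy-3-(3-methylbut-2-en-1-yl)phenyl]-6-(3-methylbut-2-en-1-yl)-2,3-dihydro-4H-chromen-4-one | CC(C)=CCc1cc([C@@H]2COc3cc(O)c(CC=C(C)C)c(O)c3C2=O)ccc1O | target

**Count**

Total step count: 14. Longest linear sequence: 10 steps (steps 1–6, then 11–14).

**Steps most likely to fail**

Step 11 (proposed new method). The carbanion at C4a may be quenched by proton transfer (from the α-C–H of the ester or from traces of water) before it reaches the ester, or the hydroxy ester may enolise and eliminate in the basic fluoride medium. Either process would leave an uncyclised aryl ether or an acrylate. The fallback uses known chemistry, sets out from 15 and 12 and comes back at 21. Saponification of 15 (LiOH, THF/H2O) should give [4-(methoxymethoxy)-3-(3-methylbut-2-en-1-yl)phenyl]acetic acid F1. F1 and 12 with CsF in THF at 125 °C (sealed tube) should undergo the known insertion of an aryne into the C–O bond of a carboxylic acid: the carboxylate adds at C8a and the acyl group shifts to C4a, with the same regiocontrol by the C5 oxygen. This should give 1-[6-hydroxy-2,4-bis(methoxymethoxy)-3-(3-methylbut-2-en-1-yl)phenyl]-2-[4-(methoxymethoxy)-3-(3-methylbut-2-en-1-yl)phenyl]ethan-1-one F2. Treating F2 with paraformaldehyde and Et2NH in MeOH at reflux (α-methylenation, then 6-endo oxa-Michael closure) should give racemic 21. In this variant the ring oxygen comes from the acid and C2 from formaldehyde.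

Step 12. Hydride transfer to the electron-rich, peri-substituted C4 carbonyl may be too slow, or equilibration of C3 may not keep pace with reduction, so that the resolution is incomplete. The electron-rich benzylic alcohol may also ionise and eliminate. The fallback sets out from 21 and comes back at 23, bypassing 22 and step 13. The sodium enolate of 21 (NaHMDS, THF, −78 °C) is trapped with allyl chloroformate to give 5,7-bis(methoxymethoxy)-3-[4-(methoxymethoxy)-3-(3-methylbut-2-en-1-yl)phenyl]-6-(3-methylbut-2-en-1-yl)-2H-chromen-4-yl prop-2-en-1-yl carbonate F3. F3 with Pd2(dba)3 (a zerovalent palladium source), a tert-butyl-PHOX ligand and Meldrum's acid as proton donor in 1,4-dioxane at rt should undergo decarboxylative asymmetric protonation of the palladium enolate to give 23 directly. The ligand enantiomer that leads to (3R) is chosen by an analytical trial.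

Step 14. Acid may enolise C3 during acetal cleavage and erode the enantiomeric purity, or a freed phenol may add to a neighbouring prenyl alkene under acid and form a chroman. The fallback sets out from racemic 21 and comes back at 24. The same acidic MOM cleavage is run at the racemic stage, where no configuration is at stake and conditions can be kept as short and cold as the alkene demands, to give racemic 5,7-dihydroxy-3-[4-hydroxy-3-(3-methylbut-2-en-1-yl)phenyl]-6-(3-methylbut-2-en-1-yl)-2,3-dihydro-4H-chromen-4-one F4. F4 is resolved by preparative chromatography on a chiral stationary phase (amylose tris(3,5-dimethylphenylcarbamate), hexane/2-propanol) under neutral conditions to give 24. The (3S) enantiomer is racemised with Et3N and recycled.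

**Further compounds**

F1 | step 11 | [4-(methoxymethoxy)-3-(3-methylbut-2-en-1-yl)phenyl]acetic acid | COCOc1ccc(CC(=O)O)cc1CC=C(C)C
F2 | step 11 | 1-[6-hydroxy-2,4-bis(methoxymethoxy)-3-(3-methylbut-2-en-1-yl)phenyl]-2-[4-(methoxymethoxy)-3-(3-methylbut-2-en-1-yl)phenyl]ethan-1-one | COCOc1ccc(CC(=O)c2c(O)cc(OCOC)c(CC=C(C)C)c2OCOC)cc1CC=C(C)C
F3 | step 12 | 5,7-bis(methoxymethoxy)-3-[4-(methoxymethoxy)-3-(3-methylbut-2-en-1-yl)phenyl]-6-(3-methylbut-2-en-1-yl)-2H-chromen-4-yl prop-2-en-1-yl carbonate | C=CCOC(=O)OC1=C(c2ccc(OCOC)c(CC=C(C)C)c2)COc2cc(OCOC)c(CC=C(C)C)c(OCOC)c21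
F4 | step 14 | racemic 5,7-dihydroxy-3-[4-hydroxy-3-(3-methylbut-2-en-1-yl)phenyl]-6-(3-methylbut-2-en-1-yl)-2,3-dihydro-4H-chromen-4-one | CC(C)=CCc1cc(C2COc3cc(O)c(CC=C(C)C)c(O)c3C2=O)ccc1O
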